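**What stands.** Ring grows from starting material in the autumn run, and I want to know how fast it goes on to over-reaction product in west and south.

in all of them: starting material 0.80 M
- autumn: protic impurity 0.16 M; run made earlier
- west: protic impurity 0.0800 M; time 8.0 min
- south: protic impurity 0.0800 M; time 4.0 min

autumn run (percent of the starting material charged): time / s: ring / % = 10.0: 6.3; 15.0: 8.0; 25.0: 12.3; 30.0: 14.1; 40.0: 17.0; 50.0: 20.8

(standard deviation of a reading: 1 percentage point)

- the numbers in the tables scatter with a standard deviation of 1 percentage point
- no earlier run changes the charge of protic impurity; that part of a forecast is a guess

* which of the two there is more of at the end, west (ring / over-reaction product)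
* which of the two there is more of at the end, south (ring / over-reaction product)
* how much ring is there at the end, in percent of the starting material charged: west
* how much ring is there at the end, in percent of the starting material charged: south

**First chain.** My own reckoning starts from the first reading, a making constant of 0.00630 s⁻¹. Unhindered, that puts 27.0% in ring at 50.0 s, but I read 20.8%. I charge the gap to a first-order drain on ring, the intermediate of a consecutive reaction. The gap divided by the area under the ring curve, roughly half the last reading times its time, gives 0.0120 s⁻¹. Ring is then making/(drain − making) × (exp(−making·t) − exp(−drain·t)), which gives 18.2% in south and 5.05% in west.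

**Weak link.** The making constant of that chain rests on one reading with a scatter of 1 percentage point, and the drain comes from a gap of 6.2 points. The reading at 15.0 s gives 0.00533 s⁻¹, so I take the mean, 0.00582 s⁻¹. Now 25.2% is made, the drain is 0.00853 s⁻¹, and the ring half-life is 1.35 min. No run varies the protic impurity, so keeping these constants is a guess. I commit to 25.4% ring in south and 9.57% in west. What has passed through ring is 49.8% in south and 84.3% in west, more than the ring in each , so I expect over-reaction product to lead in both.

**The forecast.** It names over-reaction product for west and ring for south, with ring at 36% (15% to 58%) in west and 47% (28% to 64%) in south: “So I expect ring to lead at 4 min and the over-reaction product to lead narrowly at 8 min.” My ring figures are lower than these , and we differ on south.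

**The flask.** West holds 7.05% ring against 68.6% over-reaction product; south holds 19.0% against 42.9%.

    2 starting material ⇌ open dimer (K = 0.400 M⁻¹, k = 0.00144 M⁻¹ s⁻¹)
    starting material + ring → side product (k = 0.00202 M⁻¹ s⁻¹)
    ring → over-reaction product (k = 0.00871 s⁻¹)
    starting material + protic impurity → quenched substrate (k = 0.0307 M⁻¹ s⁻¹)
    starting material → ring (k = 0.00643 s⁻¹)

South at 4.0 min has stood 2.96 of my ring half-lives. Ring in south, each step taken net, is made 1.54 times as fast as it is used up at 1.17 min, but 0.612 times as fast at 4.00 min, so its peak lies between those times and the asked time is on the falling side. The neighbouring flask, south read at 6.0 min, stands at 4.44 half-lives, where my formula gives 16.5% ring; the computed flask holds 11.9%.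

All runs were generated by integration with constants of no real substance, noise included.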